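**Plan**
1. The target is (13R)-8α,15-epoxylabdan-16-yl acetate: an oxocane (ring atoms O, C8, C9, C11, C12, C13, C14, C15) trans-fused to a drimane-type decalin (labdane numbering).
2. Retrosynthesis: C16–OAc ⇐ C16–OH ⇐ exocyclic C13=C16 (hydroboration); C15H2 ⇐ lactone C15=O; then C14–C15 and C11–C12 are cut together. This excises a 2-methylenepropane-1,3-diyl unit (C12, C13, C14, C16) and, on rejoining C11 to C15, leaves (+)-sclareolide.
3. Enabling feature: C15 (on the ring oxygen) and C11 (on C9) are the ends of the chain C15–O–C8–C9–C11. Joined, they are the acyl carbon and α-carbon of a five-membered lactone (O, C8, C9, C11, C15), so a three-carbon unit can be inserted into the acyl–Cα bond (5 → 8 ring expansion) once C11 carries a carbanion-stabilising sulfone.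
4. Forward: sclareolide → C11 sulfone → one-pot alkylation / fluoride-triggered cyclisation–fragmentation (eight-membered lactone) → lactone to cyclic ether → desulfonylation → hydroboration–oxidation → acetylation.
5. Stereochemistry: C5, C8, C9, C10 come unchanged from sclareolide (no bond to C8 or C9 is broken, so the trans fusion is kept); C13 is set by α-face hydroboration of the exocyclic alkene, anti to the axial C8 and C10 methyls.

Key step: step 3

Remark on numbering: the lactone carbonyl carbon of sclareolide is called C15 and its α-carbon C11, as in the target.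
Remark on epimers: the sulfone-bearing C11 of 11, 13 and 14 and the acetal carbon C15 of 13 are expected as epimer mixtures and are drawn without configuration; both centres end as CH2.

**Step 1**
Reactants: 1 (+)-sclareolide
Product: 3 11α-(phenylsulfanyl)sclareolide, via lithium enolate 2 (not isolated)
Conditions: LiN(iPr)2, THF, −78 °C; PhSSPh, THF–DMPU, −78 → 0 °C; dilute aqueous HCl quench
Reagents that add atoms: diphenyl disulfide, c1ccc(cc1)SSc1ccccc1
Why: α-Sulfenylation of a lactone enolate by a disulfide is standard, and the electrophile should enter C11 from the α-face, anti to the axial C8 and C10 methyl groups, although the configuration at C11 is immaterial because this centre is deprotonated again in step 3.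

**Step 2**
Reactants: 3 11α-(phenylsulfanyl)sclareolide
Product: 5 11α-(phenylsulfonyl)sclareolide, via sulfoxide 4 (not isolated)
Conditions: mCPBA (2.5 equiv), CH2Cl2, 0 °C
Reagents that add atoms: 3-chloroperoxybenzoic acid, O=C(OO)c1cccc(Cl)c1
Why: Peracid oxidation of an aryl alkyl sulfide to the sulfone through the sulfoxide is routine, and excess oxidant at 0 °C should carry sulfoxide 4 on before it can undergo thermal syn-elimination towards C9.

**Step 3**
Reactants: 5 11α-(phenylsulfonyl)sclareolide; 6 [2-(chloromethyl)prop-2-en-1-yl]trimethylsilane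
Product: 11 11-(phenylsulfonyl)-8α,15-epoxylabd-13(16)-en-15-one (eight-membered lactone), via sodium enolate 7 (not isolated), via C11-allylated allylsilane lactone 8 (not isolated), via bicyclic alkoxide 9 (not isolated), via sulfonyl carbanion 10 (not isolated)
Conditions: NaH, THF–DMF, 0 °C; 6, 0 → 45 °C; then Bu4N[Ph3SiF2] (anhydrous), 0 °C → rt; AcOH, −40 °C
Reagents that add atoms: [2-(chloromethyl)prop-2-en-1-yl]trimethylsilane (6), C=C(CCl)C[Si](C)(C)C
Why: Proposed new method: the sodium enolate 7 is C-alkylated by allylic chloride 6 on its less hindered α-face (SN2, C11–C12 bond) to give 8, and fluoride then turns the allylsilane into an allyl anion equivalent whose terminus C14 adds to the neighbouring lactone carbonyl C15 in a 5-exo-trig closure (C14–C15 bond) to give the cis-fused bicyclic alkoxide 9. Retro-Claisen cleavage of the shared C11–C15 bond of 9, with the sulfonyl-stabilised carbanion 10 as leaving group, merges the two five-membered rings into the eight-membered lactone, which therefore arises by a three-atom ring expansion and not by a direct medium-ring closure. The closest known reaction type is the three-carbon ring expansion of 2-(phenylsulfonyl)cycloalkanones with 2-(halomethyl)allylsilanes (alkylation, then fluoride-induced allylsilane addition and fragmentation), which is established for ketone carbonyls but not for the acyl–Cα bond of a lactone. The selectivity needed is the partition of 9 towards C–C and not C8–O cleavage, and it is secured because expulsion of the tertiary C8 alkoxide is reversible (the alkoxide stays tethered and re-adds to the ketone it would leave behind), whereas C–C cleavage gains ester resonance, relieves the crowded quaternary C11 and ends in a carbanion that is protonated on quenching. No stereocentre of the target is formed: C5, C8, C9 and C10 are untouched because neither the C8–O nor the C9–C11 bond is broken, the transient centres C11 and C15 of 8 and 9 follow from α-face alkylation and the obligatory cis ring fusion, and C11 of 11 is later reduced to CH2. The cold acetic acid quench protonates 10 kinetically and keeps the alkene exocyclic at C13.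

**Step 4**
Reactants: 11 11-(phenylsulfonyl)-8α,15-epoxylabd-13(16)-en-15-one
Product: 13 15-acetoxy-11-(phenylsulfonyl)-8α,15-epoxylabd-13(16)-ene, via aluminium hemiacetal 12 (not isolated)
Conditions: iBu2AlH, CH2Cl2, −78 °C; then pyridine, DMAP, Ac2O, −78 → 0 °C
Reagents that add atoms: acetic anhydride, CC(=O)OC(C)=O
Why: Reductive acetylation of an ester: one hydride adds to the lactone carbonyl and the aluminium hemiacetal 12, stable at −78 °C, is acetylated in the same flask before the eight-membered ring can open to a hydroxy aldehyde, while sulfone and alkene are inert and the new acetal centre C15 (epimer mixture) is removed in step 5.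

**Step 5**
Reactants: 13 15-acetoxy-11-(phenylsulfonyl)-8α,15-epoxylabd-13(16)-ene
Product: 14 11-(phenylsulfonyl)-8α,15-epoxylabd-13(16)-ene
Conditions: Et3SiH, BF3·OEt2, CH2Cl2, −78 → −40 °C
Reagents that add atoms: none
Why: Ionic reduction of an α-acetoxy ether: the Lewis acid ionises the anomeric acetate and the silane delivers hydride to the cyclic oxocarbenium ion at low temperature, faster than loss of the tertiary C8 cation or of a proton towards the alkene, which turns C15 into the ether methylene.

**Step 6**
Reactants: 14 11-(phenylsulfonyl)-8α,15-epoxylabd-13(16)-ene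
Product: 15 8α,15-epoxylabd-13(16)-ene
Conditions: Na(Hg) (6% Na), Na2HPO4, MeOH–THF, −20 → 0 °C
Reagents that add atoms: none
Why: Reductive desulfonylation by electron transfer cleaves the C11–S bond and methanol protonates the resulting carbanion, so that C11 becomes the required methylene, while the ether and the isolated 1,1-disubstituted alkene are inert to the buffered amalgam.

**Step 7**
Reactants: 15 8α,15-epoxylabd-13(16)-ene
Product: 17 (13R)-8α,15-epoxylabdan-16-ol, via trialkylborane 16 (not isolated)
Conditions: 9-BBN, THF, 0 °C → rt; then NaOH, H2O2, H2O, 0 °C → rt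
Reagents that add atoms: hydrogen peroxide, OO
Why: Anti-Markovnikov hydroboration–oxidation puts the hydroxyl on C16, and the bulky borane should deliver hydrogen to C13 from the α-face of the exocyclic alkene, away from the axial C8 and C10 methyl groups that lie over the β-face of the oxocane, which sets 13R with C16 cis to the C8 methyl.

**Step 8**
Reactants: 17 (13R)-8α,15-epoxylabdan-16-ol
Product: 18 (13R)-8α,15-epoxylabdan-16-yl acetate (CNP0152986.1)
Conditions: Ac2O, pyridine, DMAP (cat.), CH2Cl2, rt
Reagents that add atoms: acetic anhydride, CC(=O)OC(C)=O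
Why: Nucleophile-catalysed acetylation of the primary alcohol (DMAP) is routine and touches no stereocentre.

**Compound list**
1 | (+)-sclareolide, (3aR,5aS,9aS,9bR)-3a,6,6,9a-tetramethyldecahydronaphtho[2,1-b]furan-2(1H)-one | O=C1O[C@]2(C)CC[C@H]3C(C)(C)CCC[C@]3(C)[C@H]2C1 | starting material
2 | lithium enolate of 1 (C11=C15 enolate; not isolated) | [Li+].[O-]C1O[C@]2(C)CC[C@H]3C(C)(C)CCC[C@]3(C)[C@H]2C=1 | intermediate
3 | 11α-(phenylsulfanyl)sclareolide (PhS on the lactone α-carbon, cis to H9, trans to the C8 methyl) | O=C1O[C@]2(C)CC[C@H]3C(C)(C)CCC[C@]3(C)[C@H]2[C@@H]1Sc1ccccc1 | intermediate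
4 | 11α-(phenylsulfinyl)sclareolide (mixture at sulfur; not isolated) | O=C1O[C@]2(C)CC[C@H]3C(C)(C)CCC[C@]3(C)[C@H]2[C@@H]1S(=O)c1ccccc1 | intermediate
5 | 11α-(phenylsulfonyl)sclareolide | O=C1O[C@]2(C)CC[C@H]3C(C)(C)CCC[C@]3(C)[C@H]2[C@@H]1S(=O)(=O)c1ccccc1 | intermediate
6 | [2-(chloromethyl)prop-2-en-1-yl]trimethylsilane | C=C(CCl)C[Si](C)(C)C | starting material
7 | sodium enolate of 5 (not isolated) | [Na+].[O-]C1O[C@]2(C)CC[C@H]3C(C)(C)CCC[C@]3(C)[C@H]2C=1S(=O)(=O)c1ccccc1 | intermediate
8 | 11-(phenylsulfonyl)-11-{2-[(trimethylsilyl)methyl]prop-2-en-1-yl}sclareolide (allyl group α, sulfonyl β; not isolated) | O=C1O[C@]2(C)CC[C@H]3C(C)(C)CCC[C@]3(C)[C@H]2[C@@]1(CC(=C)C[Si](C)(C)C)S(=O)(=O)c1ccccc1 | intermediate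
9 | tetrabutylammonium alkoxide of the cis-fused bicyclic hemiketal formed by bonding C14 to C15 (new methylenecyclopentane ring on the α-face; O− and PhSO2 both β; not isolated) | CCCC[N+](CCCC)(CCCC)CCCC.[O-][C@@]14O[C@]2(C)CC[C@H]3C(C)(C)CCC[C@]3(C)[C@H]2[C@]1(S(=O)(=O)c1ccccc1)CC(=C)C4 | intermediate
10 | tetrabutylammonium salt of the C11 carbanion of 11 (not isolated) | CCCC[N+](CCCC)(CCCC)CCCC.O=C1O[C@]2(C)CC[C@H]3C(C)(C)CCC[C@]3(C)[C@H]2[C-](S(=O)(=O)c2ccccc2)CC(=C)C1 | intermediate
11 | 11-(phenylsulfonyl)-8α,15-epoxylabd-13(16)-en-15-one (eight-membered lactone trans-fused to the decalin, exocyclic methylene at C13, C11 epimers) | O=C1O[C@]2(C)CC[C@H]3C(C)(C)CCC[C@]3(C)[C@H]2C(S(=O)(=O)c2ccccc2)CC(=C)C1 | intermediate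
12 | diisobutylaluminium hemiacetal of 11 (not isolated) | CC(C)C[Al](CC(C)C)OC1O[C@]2(C)CC[C@H]3C(C)(C)CCC[C@]3(C)[C@H]2C(S(=O)(=O)c2ccccc2)CC(=C)C1 | intermediate
13 | 15-acetoxy-11-(phenylsulfonyl)-8α,15-epoxylabd-13(16)-ene (C11 and C15 epimers) | CC(=O)OC1O[C@]2(C)CC[C@H]3C(C)(C)CCC[C@]3(C)[C@H]2C(S(=O)(=O)c2ccccc2)CC(=C)C1 | intermediate
14 | 11-(phenylsulfonyl)-8α,15-epoxylabd-13(16)-ene (C11 epimers) | C=C1CCO[C@]2(C)CC[C@H]3C(C)(C)CCC[C@]3(C)[C@H]2C(S(=O)(=O)c2ccccc2)C1 | intermediate
15 | 8α,15-epoxylabd-13(16)-ene (5S,8R,9R,10S) | C=C1CCO[C@]2(C)CC[C@H]3C(C)(C)CCC[C@]3(C)[C@H]2CC1 | intermediate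
16 | B-[(13R)-8α,15-epoxylabdan-16-yl]-9-borabicyclo[3.3.1]nonane (not isolated) | C1CCC2CCCC1B2C[C@H]1CCO[C@]2(C)CC[C@H]3C(C)(C)CCC[C@]3(C)[C@H]2CC1 | intermediate
17 | (5S,8R,9R,10S,13R)-8α,15-epoxylabdan-16-ol | OC[C@H]1CCO[C@]2(C)CC[C@H]3C(C)(C)CCC[C@]3(C)[C@H]2CC1 | intermediate
18 | (5S,8R,9R,10S,13R)-8α,15-epoxylabdan-16-yl acetate | CC(=O)OC[C@H]1CCO[C@]2(C)CC[C@H]3C(C)(C)CCC[C@]3(C)[C@H]2CC1 | target

**Totals**
Total step count: 8. Longest linear sequence: 8 steps (from 1; 6 is bought).

**Steps most likely to fail**

1. Step 3 (proposed new method). The tetrahedral adduct may partition towards expulsion of the C8 alkoxide (a cyclopentanone instead of ring expansion), the allylsilane may be protodesilylated before it adds, or C-alkylation at the hindered C11 may fail. The fallback uses known reaction types only: the oxocane is closed by ring-closing metathesis and the C14–C15 bond is made by Hosomi–Sakurai allylation. It sets out from 1 and rejoins the route at 18. Compound 1 is reduced with iBu2AlH (CH2Cl2, −78 °C) to sclareolide lactol F1. Wittig methylenation (Ph3PCH3Br, KOtBu, THF, reflux) gives the ring-opened 8α-hydroxy-9-allyl decalin F2. The tertiary hydroxyl is converted with DMSO/Ac2O/AcOH (Pummerer-type) into methylthiomethyl ether F3. SO2Cl2 (CH2Cl2, −78 °C) gives chloromethyl ether F4, which is not isolated and is treated with 2-[(trimethylsilyl)methyl]allyl acetate and ZnBr2 to give diene acetate F5. Ring-closing metathesis (second-generation Grubbs catalyst, RuCl2(=CHPh)(H2IMes)(PCy3), toluene, 80 °C, high dilution) should close oxocene F6 at C12=C13, helped by the trans-diequatorial placement of the two chains on ring B. Hydrogenation with [Ir(cod)(PCy3)(py)]PF6 under H2 from the α-face should give 18.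

2. Step 4 (with its follow-up, step 5). The aluminium hemiacetal of the medium-ring lactone may collapse with ring opening before it is acetylated, or be over-reduced; in the ionic reduction the tertiary-alkyl oxocarbenium ion may lose the C8 cation. The fallback avoids any cation at C15; it sets out from 11 and returns at 14. Lawesson's reagent (toluene, 100 °C) gives thionolactone F7. LiBEt3H then MeI (THF, −78 °C) gives S-methyl monothioacetal F8. Radical desulfurisation with Ph3SnH/AIBN (toluene, 110 °C) gives 14.

3. Step 7. Facial selectivity of borane addition to the conformationally mobile oxocane may be poor or reversed. The fallback sets out from 15 and returns at 17. Epoxidation (mCPBA, NaHCO3, CH2Cl2, 0 °C) gives spiro-epoxide F9. Meinwald rearrangement (BF3·OEt2, or MeAl(OAr)2 with Ar = 4-bromo-2,6-di-tert-butylphenyl, CH2Cl2, −78 °C) gives aldehyde F10. Hydride migrates from C16 to C13 anti to the departing oxygen, so a reagent that prefers the same face as the borane now gives the opposite C13 configuration. If both faces react, the epimerisable aldehyde can also be equilibrated at C13 with DBU. NaBH4 (MeOH, 0 °C) then gives 17.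

**Further compounds**
F1 | step 3 | sclareolide lactol (hemiacetal, anomer mixture) | OC1O[C@]2(C)CC[C@H]3C(C)(C)CCC[C@]3(C)[C@H]2C1
F2 | step 3 | (1R,2R,4aS,8aS)-2,5,5,8a-tetramethyl-1-(prop-2-en-1-yl)decahydronaphthalen-2-ol | O[C@]1(C)CC[C@H]2C(C)(C)CCC[C@]2(C)[C@H]1CC=C
F3 | step 3 | methylthiomethyl ether of F2 | CSCO[C@]1(C)CC[C@H]2C(C)(C)CCC[C@]2(C)[C@H]1CC=C
F4 | step 3 | chloromethyl ether of F2 (not isolated) | ClCO[C@]1(C)CC[C@H]2C(C)(C)CCC[C@]2(C)[C@H]1CC=C
F5 | step 3 | 2-methylidene-4-[(C8-decalinyl)oxy]butyl acetate carrying the C9 allyl group | CC(=O)OCC(=C)CCO[C@]1(C)CC[C@H]2C(C)(C)CCC[C@]2(C)[C@H]1CC=C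
F6 | step 3 | 8α,15-epoxylabd-12-en-16-yl acetate | CC(=O)OCC1CCO[C@]2(C)CC[C@H]3C(C)(C)CCC[C@]3(C)[C@H]2CC=1
F7 | step 4 | 11-(phenylsulfonyl)-8α,15-epoxylabd-13(16)-ene-15-thione (thionolactone) | S=C1O[C@]2(C)CC[C@H]3C(C)(C)CCC[C@]3(C)[C@H]2C(S(=O)(=O)c2ccccc2)CC(=C)C1
F8 | step 4 | 15-(methylsulfanyl)-11-(phenylsulfonyl)-8α,15-epoxylabd-13(16)-ene | CSC1O[C@]2(C)CC[C@H]3C(C)(C)CCC[C@]3(C)[C@H]2C(S(=O)(=O)c2ccccc2)CC(=C)C1
F9 | step 7 | 13,16-epoxide of 15 (oxirane oxygen on the β-face) | C1O[C@]12CCO[C@]3(C)CC[C@H]4C(C)(C)CCC[C@]4(C)[C@H]3CC2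
F10 | step 7 | (13R)-8α,15-epoxylabdan-16-al | O=C[C@H]1CCO[C@]2(C)CC[C@H]3C(C)(C)CCC[C@]3(C)[C@H]2CC1
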